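**Conventions.** Ring A = cyclohexene C5=C10–C9–C8–C7–C6. Ring B = lactone O–C8–C7–C11(=C13)–C12(=O). C14 = oxymethyl carbon on C10. The side chain on C5 is C4(C15H3)–C3–C2–C1–OH. TBDPS = tert-butyldiphenylsilyl, PMB = 4-methoxybenzyl.

## The problem

Target 30 is a 1,10-seco-eudesmanolide in which ring A and ring B share the C7–C8 bond. The rings are trans-fused and the C6 acetate is cis to the C7–C11 bond, hence pseudoaxial on the half-chair of ring A; the descriptors are 4S, 6S, 7S, 8R. C6, C7 and C8 are contiguous, so C8 can direct C7 across the five-membered ring and the ring fusion can then bias a reagent at C6. C4 is insulated from the ring by the tetrasubstituted C5=C10 bond and has to arrive with a building block. Three oxygen functions in three different states (free C1–OH, C6 acetate, C14 methacrylate) must be told apart, and the two acrylate-type acceptors plus the ionizable allylic acetate rule out nucleophiles, hydrides and strong base at the end. Whenever C6 is a ketone the lactone oxygen on C8 is β to it, so elimination and aromatization of ring A is a standing threat. The structure opens up because C7 and C11 are the β- and α-carbons of a butenolide (ring B), C6 sits at an oxidation level an acyl anion can deliver, and C6–C5–C4(C15)–C3–C2–C1 is the chain of (S)-citronellal with its methyl-bearing stereocentre in place.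

## Retrosynthesis

**O–Si at C1, ester C–O at C14, O–PMB at C14 (30 ⇐ 29 ⇐ 28 ⇐ 27).** The last bonds made are heteroatom bonds. Two free primary alcohols could not be differentiated by an acylating agent, so C1 is carried as a TBDPS ether and C14 as a PMB ether. Fluoride and DDQ remove them without touching the acetate or the acceptors. The forward steps need only mild, non-nucleophilic reagents.

**C11=C13 (27 ⇐ 26 ⇐ 25).** The methylene is traced back to the loss of trimethylamine from ammonium salt 26, i.e. to Mannich base 25. Carrying the free methylene further back would expose it to the hydride needed at C6, and a late enolate methylenation would not tolerate the C6 acetate. The β-amino lactone is inert to hydride and acid and keeps the acceptor latent.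

**C6–O acyl bond and C6–H bond (25 ⇐ 24 ⇐ 23).** The acetate goes back to alcohol 24 and this to enone 23. The hydroxyl must be pseudoaxial and cis to C7–C11, which is the product of equatorial hydride delivery by a bulky borohydride; the fully substituted C10 blocks conjugate reduction. The C6 ketone is wanted anyway, because it makes C5 nucleophilic for the ring closure.

**C5=C10, σ and π (23 ⇐ 21 ⇐ 20 ⇐ 19).** Ring A is opened at its double bond in the aldol sense: C5 as nucleophile, the C10 ketone as electrophile. This leads to 1,5-diketone 21, its C10 dioxolane 20 and the C6 dithiane 19. Compared with cuts at C7–C8 or C8–C9, the alkene geometry is fixed by the ring, no stereocentre is formed, and ring B with C7 and C8 can be finished beforehand. The forward reaction must close C5 onto C10 rather than C14 onto C6, and must run in acid so that the lactone oxygen, which is β to both ketones, is not expelled.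

**C6–C7 and C11–C13 (19 ⇐ 7 + 15 + 16).** In 19 the lactone carries a masked acyl group on its β-carbon and an aminomethyl group on its α-carbon. Both bonds are cut at once: dithiane 7 as the C6 acyl anion, butenolide 15 as a β-electrophile and then α-nucleophile, and iminium salt 16 as C13. A stepwise alternative (acylation at C7, then separate enolization) would need a strong base a second time on a β-acyl lactone. The cut divides the molecule into a C6–C1 piece with C4 and a ring B piece with C8, C9, C10 and C14. The forward step must give 1,4-addition, attack anti to the C8 substituent, and capture of the enolate before proton transfer.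

**Dithiane 7 (7 ⇐ 5 + 6 ⇐ 4 ⇐ 2 ⇐ 1).** The C–S bonds are cut to acetal 5 and propane-1,3-dithiol 6. The silyl ether goes back to alcohol 4 and its C1–O to the trisubstituted alkene of citronellal acetal 2, from (S)-citronellal 1. The aldehyde is held as an O,O-acetal while the alkene is ozonized, because a dithiane would not survive ozone. The sulfur is introduced afterwards.

**Butenolide 15 (15 ⇐ 14 ⇐ 13 ⇐ 12 ⇐ 11 ⇐ 10 ⇐ 8 + 9).** The ring B alkene C7=C11 is cut by ring-closing metathesis to acrylate 14 and the ester to allylic alcohol 13. The C7–C8 bond is cut to aldehyde 12 and an alkenylzinc reagent, and this step sets C8 by catalyst control. Aldehyde 12 comes from ester 11, the ketal of keto ester 10, which is made from ethyl 4-chloro-3-oxobutanoate 8 and PMB alcohol 9. C8–C9–C10–C14 are thus bought as one C4 unit with the C10 ketone and the C14 oxygen already present.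

## Roads not taken

**Alternative 1:** chromium-mediated ring-closing allylation with lactonization. The cut is C7–C8 together with O–C12. Open-chain bromo aldehyde A2 (C8 aldehyde, (Z)-2-(bromomethyl)enoate C13–C11(C12)=C7, C6 as PMB ether, C5=C10 already present) would be treated with CrCl2. The allylchromium reagent formed by divalent chromium adds through C7 to C8 and the C8 alkoxide closes onto the C12 ester, giving bicycle A1.
- Merits: both rings close in one operation and the methylene lactone is formed directly. C6 is never a ketone, so there is no β-acyloxy ketone hazard and no hydride step. The end game is shorter, and in this respect the road is better than the chosen one.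
- Weak points: A2 needs a stereodefined acyclic tetrasubstituted alkene with four different carbon substituents and a C6 carbinol set next to it. Its aldehyde is β,γ-unsaturated and prone to conjugate. Six-membered closures of this type have a documented tendency toward cis-fused lactones, so the trans fusion with C6 cis to C11 is not assured.
- Comparison: the chosen plan offers precursors reachable in a few steps from the chiral pool and one catalytic asymmetric step, an alkene whose geometry is dictated by the ring, and C7 set by simple approach control on a five-membered ring.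

**Alternative 2:** nickel-catalysed alkyne insertion into a cyclobutanone. The cut is C5–C6 and C9–C10. Ni(cod)2 (zerovalent nickel) with a chiral phosphine would couple 3-benzyloxycyclobutanone A4 with silyl alkyne A5 by oxidative cyclization, β-carbon elimination and reductive elimination, giving cyclohexenone A3.
- Merits: ring A and its tetrasubstituted alkene arise in one catalytic step from two simple pieces, and C8 is set by desymmetrization. In speed of ring A assembly it beats the chosen plan.
- Weak points: silicon normally ends on the nickel-bound carbon, which is the needed regiochemistry, but the branched C4 substituent hinders bond formation at C5. Enantiotopic C–C selection in an intermolecular case has thin precedent, and the fixed C4 centre creates a matched/mismatched problem. After the key step, all of ring B, the C7 centre, the change of C10–Si into C10–CH2O and a benzyl removal next to alkenes remain, and A3 is itself a β-alkoxy ketone.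
- Comparison: the chosen plan has ring B, C7, C8 and the masked C11=C13 in place after one operation, whereas here most of the stereochemical and functional work follows the key step.

**Alternative 3:** intramolecular Horner–Wadsworth–Emmons closure of ring A. The cut is C5=C10, as in the chosen route. β-Keto phosphonate A7 (phosphorus on C5, free C10 ketone) would be closed with LiCl and i-Pr2NEt to enone A6, which is the same compound as 23.
- Merits: only C5 can act as nucleophile, so the C14-onto-C6 closure cannot occur. In regiochemical certainty this road is better.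
- Weak points: A7 requires C6 to enter at the carboxyl level on C7 and a branched phosphonate anion to be acylated next to a lactone and a Mannich base. Olefination of a ketone by an α-substituted keto phosphonate to a tetrasubstituted alkene is slow. The amine base meets the C10 ketone, whose C9 enolate can expel the C8 carboxylate freely.
- Comparison: the chosen plan reaches the same enone in fewer steps, because the dithiane delivers C6 and C5 together at the right oxidation level, and it closes the ring in acid.

Key step: step 11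

Remark on the chemistry: (S)-citronellal is taken to be of high enantiomeric purity; material from the antipode would be a C4-epimeric diastereomer from step 11 onwards and removable there.

## Route

Step 1
Reactants: 1 (S)-citronellal
Product: 2 (6S)-8,8-dimethoxy-2,6-dimethyloct-2-ene
Conditions: HC(OMe)3, MeOH, TsOH·H2O (1 mol %), 0 °C to rt
Reagents that add atoms: trimethyl orthoformate, COC(OC)OC
Why: Acid-catalysed acetalization driven by the orthoformate; the low acid loading and temperature avoid the carbonyl-ene cyclization of citronellal, and the O,O-acetal, unlike a dithiane, tolerates ozone in step 2.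

Step 2
Reactants: 2 citronellal dimethyl acetal
Product: 4 (4S)-6,6-dimethoxy-4-methylhexan-1-ol, via aldehyde 3 (not isolated)
Conditions: O3, CH2Cl2/MeOH, −78 °C; then NaBH4, −78 °C to rt
Reagents that add atoms: ozone, [O-][O+]=O
Why: Ozonolysis of the electron-rich trisubstituted alkene with reductive work-up; the acetal is inert to both reagents and the stereocentre is remote from the reacting site.

Step 3
Reactants: 4 hydroxy acetal
Product: 5 tert-butyl{[(4S)-6,6-dimethoxy-4-methylhexyl]oxy}diphenylsilane
Conditions: TBDPSCl, imidazole, CH2Cl2, rt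
Reagents that add atoms: tert-butyl(chloro)diphenylsilane, CC(C)(C)[Si](Cl)(c1ccccc1)c1ccccc1
Why: Silyl ether formation at the primary alcohol; TBDPS is chosen because it must survive organolithium reagents, Hg(ClO4)2, aqueous HCl and DDQ and be removed last.

Step 4
Reactants: 5 silyl ether acetal; 6 propane-1,3-dithiol
Product: 7 tert-butyl{[(4S)-5-(1,3-dithian-2-yl)-4-methylpentyl]oxy}diphenylsilane
Conditions: BF3·OEt2 (0.2 equiv), CH2Cl2, −20 to 0 °C
Reagents that add atoms: none
Why: Lewis-acid-catalysed transthioacetalization through oxocarbenium and thionium ions, driven by the stronger C–S bonds; the silyl ether tolerates the brief cold exposure to BF3.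

Step 5
Reactants: 8 ethyl 4-chloro-3-oxobutanoate; 9 4-methoxybenzyl alcohol
Product: 10 ethyl 4-[(4-methoxybenzyl)oxy]-3-oxobutanoate
Conditions: NaH (2.2 equiv), THF, 0 °C to rt; aq NH4Cl
Reagents that add atoms: none
Why: Williamson ether synthesis on the activated α-chloro ketone; the second equivalent of NaH holds the keto ester as its enolate and so suppresses self-condensation.

Step 6
Reactants: 10 PMB keto ester
Product: 11 ethyl 2-(2-{[(4-methoxybenzyl)oxy]methyl}-1,3-dioxolan-2-yl)acetate
Conditions: Me3SiOCH2CH2OSiMe3, Me3SiOTf (5 mol %), CH2Cl2, −78 to −20 °C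
Reagents that add atoms: 1,2-bis(trimethylsilyloxy)ethane, C[Si](C)(C)OCCO[Si](C)(C)C
Why: Silyl-transfer ketalization driven by formation of hexamethyldisiloxane; the aprotic low-temperature conditions spare the PMB ether and avoid transesterification.

Step 7
Reactants: 11 ketal ester
Product: 12 2-(2-{[(4-methoxybenzyl)oxy]methyl}-1,3-dioxolan-2-yl)acetaldehyde
Conditions: i-Bu2AlH (1.1 equiv), CH2Cl2, −78 °C; aq KNaC4H4O6
Reagents that add atoms: none
Why: Partial reduction of the ester; the tetrahedral aluminium hemiacetal is stabilized by chelation to a ketal oxygen and collapses to the aldehyde only on work-up.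

Step 8
Reactants: 12 ketal aldehyde
Product: 13 (2R,3E)-1-(2-{[(4-methoxybenzyl)oxy]methyl}-1,3-dioxolan-2-yl)oct-3-en-2-ol
Conditions: 1-hexyne, Cy2BH, toluene, 0 °C to rt; Me2Zn, −78 °C; (−)-MIB (5 mol %), then 12, −20 to 0 °C; aq NH4Cl
Reagents that add atoms: 1-hexyne, C#CCCCC
Why: Syn hydroboration gives the (E)-alkenylborane and boron-to-zinc exchange the alkenylzinc reagent; the amino alcohol–zinc complex delivers the alkenyl group to the Si face of the aldehyde (catalytic asymmetric alkenylzinc addition), which for this substitution pattern is the 2R carbinol, the future C8. The butyl tail is a placeholder that leaves as hex-1-ene in step 10.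

Step 9
Reactants: 13 allylic alcohol
Product: 14 (2R,3E)-1-(2-{[(4-methoxybenzyl)oxy]methyl}-1,3-dioxolan-2-yl)oct-3-en-2-yl prop-2-enoate
Conditions: acryloyl chloride, Et3N, DMAP (cat.), CH2Cl2, 0 °C
Reagents that add atoms: acryloyl chloride, C=CC(=O)Cl
Why: O-acylation through the acylpyridinium ion; the carbinol centre is not involved.

Step 10
Reactants: 14 acrylate
Product: 15 (5R)-5-[(2-{[(4-methoxybenzyl)oxy]methyl}-1,3-dioxolan-2-yl)methyl]furan-2(5H)-one
Conditions: (H2IMes)(PCy3)Cl2Ru=CHPh (second-generation Grubbs catalyst, 5 mol %), CH2Cl2, 40 °C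
Reagents that add atoms: none
Why: Ring-closing metathesis of an allylic acrylate to the butenolide with loss of hex-1-ene; the five-membered ring forms readily with this catalyst and the allylic stereocentre is untouched.

Step 11
Reactants: 7 dithiane; 15 butenolide; 16 N,N-dimethylmethyleneiminium iodide (Me2N=CH2 iodide, Eschenmoser's salt)
Product: 19 trans,trans-Mannich base (3R,4S,5R)-4-{2-[(2S)-5-(tert-butyldiphenylsilyloxy)-2-methylpentyl]-1,3-dithian-2-yl}-3-[(dimethylamino)methyl]-5-[(2-{[(4-methoxybenzyl)oxy]methyl}-1,3-dioxolan-2-yl)methyl]oxolan-2-one, via lithiated dithiane 17 (not isolated), via lithium enolate 18 (not isolated)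
Conditions: 7, n-BuLi, THF, −30 °C; HMPA (3 equiv), −78 °C; 15, −78 °C; then 16, −78 to 0 °C
Reagents that add atoms: none
Why: Deprotonation of 7 gives 2-lithio-1,3-dithiane 17, which as a solvent-separated ion pair in HMPA adds in the Michael sense to C7, the β-carbon of 15, and the lithium enolate 18 is then aminomethylated at C11 by the iminium ion of 16 (Mannich reaction), so C6–C7 and C11–C13 form in one flask. The closest known reaction type is the tandem conjugate addition of lithiated dithianes to γ-substituted butenolides with electrophilic trapping of the lactone enolate, together with the aminomethylation of lactone lithium enolates by this iminium salt. No ring closes; ring B is brought in intact by 15 with C8 fixed. C7 is set by approach control on the nearly planar five-membered ring, the carbanion entering anti to the C8 side chain (trans C7/C8, 7S in the target numbering). C11 is set the same way, the iminium ion approaching anti to the very large dithianyl group on C7; this centre becomes trigonal in step 16, so its selectivity does not matter. The step needs 1,4- over 1,2-addition and nucleophilic rather than basic behaviour toward the acidic C8 hydrogen: the soft sulfur-stabilized anion with HMPA secures the former and the low temperature limits the latter. HMPA also takes lithium away from the ketal oxygens, so no chelation-directed syn delivery competes. The dithiane arrives as the latent C6 ketone and the amine as the latent C11=C13 methylene.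

Step 12
Reactants: 19 Mannich base dithiane
Product: 20 (3R,4S,5R)-4-[(3S)-6-(tert-butyldiphenylsilyloxy)-3-methylhexanoyl]-3-[(dimethylamino)methyl]-5-[(2-{[(4-methoxybenzyl)oxy]methyl}-1,3-dioxolan-2-yl)methyl]oxolan-2-one
Conditions: Hg(ClO4)2·3H2O, CaCO3, THF/H2O (5:1), 0 °C to rt
Reagents that add atoms: water, O
Why: Thiophilic divalent mercury binds both sulfur atoms and water hydrolyses the thionium ion to the C6 ketone (dithiane hydrolysis). CaCO3 neutralizes the acid released, so the dioxolane, the silyl ether and the trans,trans lactone are kept; the tertiary amine only costs extra mercury salt.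

Step 13
Reactants: 20 keto ketal
Product: 23 bicyclic enone (3R,3aS,7aR)-5-[(2S)-5-(tert-butyldiphenylsilyloxy)pentan-2-yl]-3-[(dimethylamino)methyl]-6-{[(4-methoxybenzyl)oxy]methyl}-3,3a,7,7a-tetrahydro-1-benzofuran-2,4-dione, via diketone 21 (not isolated), via aldol 22 (not isolated)
Conditions: 1 M aq HCl/THF (1:1), rt to 45 °C; aq NaHCO3
Reagents that add atoms: none
Why: Acid hydrolyses the dioxolane to diketone 21; the C5 enol of the hindered C6 ketone then adds to the more electrophilic, unhindered α-alkoxy ketone C10 (intramolecular aldol, 6-(enolendo)-exo-trig) and the tertiary aldol 22 loses water into conjugation. Acid rather than base keeps the amine protonated and slows E1cB loss of the C8 carboxylate, which in 23 is further disfavoured because the equatorial C8–O bond lies near the nodal plane of the enol π system. No stereocentre is created.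

Step 14
Reactants: 23 bicyclic enone
Product: 24 (3R,3aR,4S,7aR)-5-[(2S)-5-(tert-butyldiphenylsilyloxy)pentan-2-yl]-3-[(dimethylamino)methyl]-4-hydroxy-6-{[(4-methoxybenzyl)oxy]methyl}-3a,4,7,7a-tetrahydro-1-benzofuran-2(3H)-one
Conditions: Li(s-Bu)3BH, THF, −78 °C; aq NH4Cl
Reagents that add atoms: none
Why: 1,2-Reduction of the enone by a bulky trialkylborohydride: conjugate delivery is blocked by the fully substituted C10, and equatorial attack from the α face gives the pseudoaxial 6β alcohol cis to the C7–C11 bond (6S), as with 2-alkylcyclohexanones and steroidal enones. The lactone is not reduced at −78 °C and the amine keeps C11–C13 masked against hydride.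

Step 15
Reactants: 24 allylic alcohol
Product: 25 (3R,3aS,4S,7aR)-5-[(2S)-5-(tert-butyldiphenylsilyloxy)pentan-2-yl]-3-[(dimethylamino)methyl]-6-{[(4-methoxybenzyl)oxy]methyl}-2-oxo-2,3,3a,4,7,7a-hexahydro-1-benzofuran-4-yl acetate
Conditions: Ac2O, Et3N, DMAP (cat.), CH2Cl2, 0 °C to rt
Reagents that add atoms: acetic anhydride, CC(=O)OC(C)=O
Why: DMAP-catalysed acetylation of the hindered secondary alcohol with retention at C6; nothing else in the molecule is acylable.

Step 16
Reactants: 25 amino acetate
Product: 27 α-methylene lactone (3aS,4S,7aR)-5-[(2S)-5-(tert-butyldiphenylsilyloxy)pentan-2-yl]-6-{[(4-methoxybenzyl)oxy]methyl}-3-methylidene-2-oxo-2,3,3a,4,7,7a-hexahydro-1-benzofuran-4-yl acetate, via ammonium iodide 26 (not isolated)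
Conditions: MeI (excess), acetone, rt; then NaHCO3, CH2Cl2/H2O, rt
Reagents that add atoms: none
Why: Exhaustive N-methylation followed by Hofmann-type E1cB elimination of trimethylamine from the β-ammonio lactone. Bicarbonate is strong enough for this activated elimination but leaves the allylic acetate and the C7 centre alone; the amine is removed before DDQ is used because DDQ would oxidize it.

Step 17
Reactants: 27 PMB ether
Product: 28 (3aS,4S,7aR)-5-[(2S)-5-(tert-butyldiphenylsilyloxy)pentan-2-yl]-6-(hydroxymethyl)-3-methylidene-2-oxo-2,3,3a,4,7,7a-hexahydro-1-benzofuran-4-yl acetate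
Conditions: DDQ (1.3 equiv), CH2Cl2/pH 7 buffer (10:1), 0 °C
Reagents that add atoms: none
Why: Oxidative PMB ether cleavage (benzylic hydride abstraction, then hydrolysis of the oxocarbenium ion); the silyl ether, the acetate and the electron-poor methylene lactone are inert, and the slight excess at 0 °C avoids over-oxidation of the allylic alcohol.

Step 18
Reactants: 28 C14 alcohol
Product: 29 [(3aS,4S,7aR)-4-acetoxy-5-[(2S)-5-(tert-butyldiphenylsilyloxy)pentan-2-yl]-3-methylidene-2-oxo-2,3,3a,4,7,7a-hexahydro-1-benzofuran-6-yl]methyl 2-methylprop-2-enoate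
Conditions: methacryloyl chloride, Et3N, DMAP (cat.), CH2Cl2, 0 °C
Reagents that add atoms: methacryloyl chloride, C=C(C)C(=O)Cl
Why: Acylation of the only free hydroxyl; tertiary amine bases do not add irreversibly to the methylene lactone at this temperature, and the C6 acetate is trans to C14 across the ring alkene and cannot migrate.

Step 19
Reactants: 29 silyl ether
Product: 30 [(3aS,4S,7aR)-4-acetoxy-5-[(2S)-5-hydroxypentan-2-yl]-3-methylidene-2-oxo-2,3,3a,4,7,7a-hexahydro-1-benzofuran-6-yl]methyl 2-methylprop-2-enoate
Conditions: HF·pyridine, pyridine/THF, 0 °C to rt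
Reagents that add atoms: none
Why: Fluoride-mediated desilylation under buffered, weakly acidic conditions; there is no basic fluoride that could add to the two acceptors or move the acyl groups.

## Compound list

1 | (S)-citronellal, (3S)-3,7-dimethyloct-6-enal | O=CC[C@@H](C)CCC=C(C)C | starting material
2 | (6S)-8,8-dimethoxy-2,6-dimethyloct-2-ene | COC(OC)C[C@@H](C)CCC=C(C)C | intermediate
3 | (4S)-6,6-dimethoxy-4-methylhexanal | COC(OC)C[C@@H](C)CCC=O | intermediate (not isolated)
4 | (4S)-6,6-dimethoxy-4-methylhexan-1-ol | COC(OC)C[C@@H](C)CCCO | intermediate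
5 | tert-butyl{[(4S)-6,6-dimethoxy-4-methylhexyl]oxy}diphenylsilane | COC(OC)C[C@@H](C)CCCO[Si](c1ccccc1)(c1ccccc1)C(C)(C)C | intermediate
6 | propane-1,3-dithiol | SCCCS | starting material
7 | tert-butyl{[(4S)-5-(1,3-dithian-2-yl)-4-methylpentyl]oxy}diphenylsilane | C1CSC(C[C@@H](C)CCCO[Si](c2ccccc2)(c2ccccc2)C(C)(C)C)SC1 | intermediate
8 | ethyl 4-chloro-3-oxobutanoate | CCOC(=O)CC(=O)CCl | starting material
9 | 4-methoxybenzyl alcohol | COc1ccc(CO)cc1 | starting material
10 | ethyl 4-[(4-methoxybenzyl)oxy]-3-oxobutanoate | CCOC(=O)CC(=O)COCc1ccc(OC)cc1 | intermediate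
11 | ethyl 2-(2-{[(4-methoxybenzyl)oxy]methyl}-1,3-dioxolan-2-yl)acetate | CCOC(=O)CC1(COCc2ccc(OC)cc2)OCCO1 | intermediate
12 | 2-(2-{[(4-methoxybenzyl)oxy]methyl}-1,3-dioxolan-2-yl)acetaldehyde | O=CCC1(COCc2ccc(OC)cc2)OCCO1 | intermediate
13 | (2R,3E)-1-(2-{[(4-methoxybenzyl)oxy]methyl}-1,3-dioxolan-2-yl)oct-3-en-2-ol | CCCC/C=C/[C@H](O)CC1(COCc2ccc(OC)cc2)OCCO1 | intermediate
14 | (2R,3E)-1-(2-{[(4-methoxybenzyl)oxy]methyl}-1,3-dioxolan-2-yl)oct-3-en-2-yl prop-2-enoate | CCCC/C=C/[C@H](OC(=O)C=C)CC1(COCc2ccc(OC)cc2)OCCO1 | intermediate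
15 | (5R)-5-[(2-{[(4-methoxybenzyl)oxy]methyl}-1,3-dioxolan-2-yl)methyl]furan-2(5H)-one | O=C1C=C[C@@H](CC2(COCc3ccc(OC)cc3)OCCO2)O1 | intermediate
16 | N,N-dimethylmethyleneiminium iodide (Eschenmoser's salt) | C=[N+](C)C.[I-] | starting material
17 | 2-lithio derivative of 7 | [Li]C1(C[C@@H](C)CCCO[Si](c2ccccc2)(c2ccccc2)C(C)(C)C)SCCCS1 | intermediate (not isolated)
18 | lithium enolate of the C7-dithianyl lactone (C7 trans to C8 substituent) | C1CSC(SC1)(C[C@@H](C)CCCO[Si](c2ccccc2)(c2ccccc2)C(C)(C)C)[C@H]2C=C(O[Li])O[C@@H]2CC3(COCc4ccc(OC)cc4)OCCO3 | intermediate (not isolated)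
19 | (3R,4S,5R)-4-{2-[(2S)-5-(tert-butyldiphenylsilyloxy)-2-methylpentyl]-1,3-dithian-2-yl}-3-[(dimethylamino)methyl]-5-[(2-{[(4-methoxybenzyl)oxy]methyl}-1,3-dioxolan-2-yl)methyl]oxolan-2-one | C1CSC(SC1)(C[C@@H](C)CCCO[Si](c2ccccc2)(c2ccccc2)C(C)(C)C)[C@H]2[C@H](CN(C)C)C(=O)O[C@@H]2CC3(COCc4ccc(OC)cc4)OCCO3 | intermediate
20 | (3R,4S,5R)-4-[(3S)-6-(tert-butyldiphenylsilyloxy)-3-methylhexanoyl]-3-[(dimethylamino)methyl]-5-[(2-{[(4-methoxybenzyl)oxy]methyl}-1,3-dioxolan-2-yl)methyl]oxolan-2-one | O=C(C[C@@H](C)CCCO[Si](c1ccccc1)(c1ccccc1)C(C)(C)C)[C@H]2[C@H](CN(C)C)C(=O)O[C@@H]2CC3(COCc4ccc(OC)cc4)OCCO3 | intermediate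
21 | (3R,4S,5R)-4-[(3S)-6-(tert-butyldiphenylsilyloxy)-3-methylhexanoyl]-3-[(dimethylamino)methyl]-5-{3-[(4-methoxybenzyl)oxy]-2-oxopropyl}oxolan-2-one | O=C(C[C@@H](C)CCCO[Si](c1ccccc1)(c1ccccc1)C(C)(C)C)[C@H]2[C@H](CN(C)C)C(=O)O[C@@H]2CC(=O)COCc3ccc(OC)cc3 | intermediate (not isolated)
22 | (3R,3aS,7aR)-5-[(2S)-5-(tert-butyldiphenylsilyloxy)pentan-2-yl]-3-[(dimethylamino)methyl]-6-hydroxy-6-{[(4-methoxybenzyl)oxy]methyl}hexahydro-1-benzofuran-2,4-dione (aldol; C5 and C6 of the bicycle unassigned) | COc1ccc(COCC2(O)C([C@@H](C)CCCO[Si](c3ccccc3)(c3ccccc3)C(C)(C)C)C(=O)[C@H]3[C@H](CN(C)C)C(=O)O[C@@H]3C2)cc1 | intermediate (not isolated)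
23 | (3R,3aS,7aR)-5-[(2S)-5-(tert-butyldiphenylsilyloxy)pentan-2-yl]-3-[(dimethylamino)methyl]-6-{[(4-methoxybenzyl)oxy]methyl}-3,3a,7,7a-tetrahydro-1-benzofuran-2,4-dione | COc1ccc(COCC2=C([C@@H](C)CCCO[Si](c3ccccc3)(c3ccccc3)C(C)(C)C)C(=O)[C@H]3[C@H](CN(C)C)C(=O)O[C@@H]3C2)cc1 | intermediate
24 | (3R,3aR,4S,7aR)-5-[(2S)-5-(tert-butyldiphenylsilyloxy)pentan-2-yl]-3-[(dimethylamino)methyl]-4-hydroxy-6-{[(4-methoxybenzyl)oxy]methyl}-3a,4,7,7a-tetrahydro-1-benzofuran-2(3H)-one (6β-alcohol, OH cis to C7–C11) | COc1ccc(COCC2=C([C@@H](C)CCCO[Si](c3ccccc3)(c3ccccc3)C(C)(C)C)[C@@H](O)[C@H]3[C@H](CN(C)C)C(=O)O[C@@H]3C2)cc1 | intermediate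
25 | (3R,3aS,4S,7aR)-5-[(2S)-5-(tert-butyldiphenylsilyloxy)pentan-2-yl]-3-[(dimethylamino)methyl]-6-{[(4-methoxybenzyl)oxy]methyl}-2-oxo-2,3,3a,4,7,7a-hexahydro-1-benzofuran-4-yl acetate | COc1ccc(COCC2=C([C@@H](C)CCCO[Si](c3ccccc3)(c3ccccc3)C(C)(C)C)[C@@H](OC(C)=O)[C@H]3[C@H](CN(C)C)C(=O)O[C@@H]3C2)cc1 | intermediate
26 | trimethylammonium iodide of 25 (N-methylated at the C13 nitrogen) | COc1ccc(COCC2=C([C@@H](C)CCCO[Si](c3ccccc3)(c3ccccc3)C(C)(C)C)[C@@H](OC(C)=O)[C@H]3[C@H](C[N+](C)(C)C)C(=O)O[C@@H]3C2)cc1.[I-] | intermediate (not isolated)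
27 | (3aS,4S,7aR)-5-[(2S)-5-(tert-butyldiphenylsilyloxy)pentan-2-yl]-6-{[(4-methoxybenzyl)oxy]methyl}-3-methylidene-2-oxo-2,3,3a,4,7,7a-hexahydro-1-benzofuran-4-yl acetate | COc1ccc(COCC2=C([C@@H](C)CCCO[Si](c3ccccc3)(c3ccccc3)C(C)(C)C)[C@@H](OC(C)=O)[C@H]3C(=C)C(=O)O[C@@H]3C2)cc1 | intermediate
28 | (3aS,4S,7aR)-5-[(2S)-5-(tert-butyldiphenylsilyloxy)pentan-2-yl]-6-(hydroxymethyl)-3-methylidene-2-oxo-2,3,3a,4,7,7a-hexahydro-1-benzofuran-4-yl acetate | OCC1=C([C@@H](C)CCCO[Si](c2ccccc2)(c2ccccc2)C(C)(C)C)[C@@H](OC(C)=O)[C@H]2C(=C)C(=O)O[C@@H]2C1 | intermediate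
29 | [(3aS,4S,7aR)-4-acetoxy-5-[(2S)-5-(tert-butyldiphenylsilyloxy)pentan-2-yl]-3-methylidene-2-oxo-2,3,3a,4,7,7a-hexahydro-1-benzofuran-6-yl]methyl 2-methylprop-2-enoate | C=C(C)C(=O)OCC1=C([C@@H](C)CCCO[Si](c2ccccc2)(c2ccccc2)C(C)(C)C)[C@@H](OC(C)=O)[C@H]2C(=C)C(=O)O[C@@H]2C1 | intermediate
30 | [(3aS,4S,7aR)-4-acetoxy-5-[(2S)-5-hydroxypentan-2-yl]-3-methylidene-2-oxo-2,3,3a,4,7,7a-hexahydro-1-benzofuran-6-yl]methyl 2-methylprop-2-enoate | C=C(C)C(=O)OCC1=C([C@@H](C)CCCO)[C@@H](OC(C)=O)[C@H]2C(=C)C(=O)O[C@@H]2C1 | target

## Step count and weak points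

Total: 19 steps. Longest linear sequence: 15 steps (steps 5–19, from 8); the dithiane branch (steps 1–4) joins at step 11.

**Step 11 (key step).** The most likely failure is proton transfer in place of C–C bond formation. The 2-alkyl dithianyl anion is a strong, hindered base, and the C8 hydrogen of 15 is acidic because its loss gives a 2-oxyfuran dienolate; this would return 7 and racemize or consume 15. Incomplete capture of enolate 18 is a second weakness. The fallback uses a less basic, softer acyl anion for the same two bonds. It sets out from acetal 5: thiophenol and BF3·OEt2 should give tert-butyl{[(4S)-4-methyl-6,6-bis(phenylsulfanyl)hexyl]oxy}diphenylsilane F1. Its lithio derivative (n-BuLi, THF, then HMPA, −78 °C) would be added to 15 and trapped with 16 as before to give the bis(phenylsulfanyl) Mannich base F2. Hydrolysis of F2 with Hg(ClO4)2 and CaCO3 in aqueous THF rejoins the route at ketone 20.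

**Step 13.** The likely failures are loss of the lactone, closure in the wrong sense, and epimerization.
- In diketone 21 the C8 oxygen is β to the C10 ketone across a freely rotating C8–C9 bond, so β-elimination of the carboxylate can compete with ring closure.
- The C14 enol can attack C6 and give an isomeric 2-alkoxy enone.
- After closure, enolization of 23 at C7 can lead to epimerization to a cis-fused lactone or to elimination and aromatization.

The fallback never liberates the C10 ketone and fixes the nucleophile. It sets out from 20: kinetic silylation at the less substituted C5 (LiN(SiMe3)2, Me3SiCl, THF, −78 °C) should give the C5 trimethylsilyl enol ether F3. TiCl4 in CH2Cl2 at −78 °C would then promote an intramolecular Mukaiyama aldol addition onto the dioxolane carbon C10 to give the bicyclic β-(2-hydroxyethoxy) ketone F4. Loss of ethylene glycol from F4 (TsOH, benzene, 50 °C) rejoins the route at enone 23.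

**Step 14.** The likely failure is poor facial selectivity. The β face of 23 carries only one axial hydrogen (H8), so the preference of the bulky hydride for equatorial attack may be modest, and the branched C5 substituent crowds both faces. The fallback accepts the opposite preference of a small hydride and inverts. It sets out from 23: NaBH4 with CeCl3·7H2O in MeOH at −78 °C (Luche reduction) should deliver hydride axially from the β face to give the 6α (6R) alcohol F5. A Mitsunobu reaction of F5 with acetic acid (PPh3, DIAD, THF, 0 °C) inverts C6 and installs the acetate in one operation, rejoining the route at 25.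

**Step 8.** The likely failure is erosion of enantioselectivity. The ketal oxygens β to the aldehyde can bind zinc and open a ligand-free background addition, and any loss would reappear after step 11 as diastereomers because C4 is fixed. The fallback separates bond formation from stereo-induction. It sets out from 12: addition of the same alkenylzinc reagent without ligand gives the racemic allylic alcohol F6. Dess–Martin oxidation gives the (E)-enone F7. Corey–Bakshi–Shibata reduction of F7 with the (S)-methyl oxazaborolidine and catecholborane at −78 °C, with the alkenyl group acting as the large substituent, returns the (R)-alcohol 13.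

## Further compounds

F1 | step 11 | tert-butyl{[(4S)-4-methyl-6,6-bis(phenylsulfanyl)hexyl]oxy}diphenylsilane | C(C[C@@H](C)CCCO[Si](c1ccccc1)(c1ccccc1)C(C)(C)C)(Sc1ccccc1)Sc1ccccc1
F2 | step 11 | (3R,4S,5R)-4-[(3S)-6-(tert-butyldiphenylsilyloxy)-3-methyl-1,1-bis(phenylsulfanyl)hexyl]-3-[(dimethylamino)methyl]-5-[(2-{[(4-methoxybenzyl)oxy]methyl}-1,3-dioxolan-2-yl)methyl]oxolan-2-one | C(C[C@@H](C)CCCO[Si](c1ccccc1)(c1ccccc1)C(C)(C)C)(Sc1ccccc1)(Sc1ccccc1)[C@H]2[C@H](CN(C)C)C(=O)O[C@@H]2CC3(COCc4ccc(OC)cc4)OCCO3
F3 | step 13 | C5 trimethylsilyl enol ether of 20 (enol ether geometry unassigned) | C[Si](C)(C)OC(=C[C@@H](C)CCCO[Si](c1ccccc1)(c1ccccc1)C(C)(C)C)[C@H]2[C@H](CN(C)C)C(=O)O[C@@H]2CC3(COCc4ccc(OC)cc4)OCCO3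
F4 | step 13 | (3R,3aS,7aR)-5-[(2S)-5-(tert-butyldiphenylsilyloxy)pentan-2-yl]-3-[(dimethylamino)methyl]-6-(2-hydroxyethoxy)-6-{[(4-methoxybenzyl)oxy]methyl}hexahydro-1-benzofuran-2,4-dione (C5 and C6 of the bicycle unassigned) | COc1ccc(COCC2(OCCO)C([C@@H](C)CCCO[Si](c3ccccc3)(c3ccccc3)C(C)(C)C)C(=O)[C@H]3[C@H](CN(C)C)C(=O)O[C@@H]3C2)cc1
F5 | step 14 | (3R,3aR,4R,7aR)-5-[(2S)-5-(tert-butyldiphenylsilyloxy)pentan-2-yl]-3-[(dimethylamino)methyl]-4-hydroxy-6-{[(4-methoxybenzyl)oxy]methyl}-3a,4,7,7a-tetrahydro-1-benzofuran-2(3H)-one (6α-alcohol, C6 epimer of 24) | COc1ccc(COCC2=C([C@@H](C)CCCO[Si](c3ccccc3)(c3ccccc3)C(C)(C)C)[C@H](O)[C@H]3[C@H](CN(C)C)C(=O)O[C@@H]3C2)cc1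
F6 | step 8 | racemic (3E)-1-(2-{[(4-methoxybenzyl)oxy]methyl}-1,3-dioxolan-2-yl)oct-3-en-2-ol | CCCC/C=C/C(O)CC1(COCc2ccc(OC)cc2)OCCO1
F7 | step 8 | (3E)-1-(2-{[(4-methoxybenzyl)oxy]methyl}-1,3-dioxolan-2-yl)oct-3-en-2-one | CCCC/C=C/C(=O)CC1(COCc2ccc(OC)cc2)OCCO1
A1 | alternative 1 | (3aS,4S,7aR)-6-{[tert-butyl(dimethyl)silyl]oxymethyl}-5-[(2S)-5-(tert-butyldiphenylsilyloxy)pentan-2-yl]-4-[(4-methoxybenzyl)oxy]-3-methylidene-3a,4,7,7a-tetrahydro-1-benzofuran-2(3H)-one | CC(C)(C)[Si](C)(C)OCC1=C([C@@H](C)CCCO[Si](c2ccccc2)(c2ccccc2)C(C)(C)C)[C@@H](OCc2ccc(OC)cc2)[C@H]2C(=C)C(=O)O[C@@H]2C1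
A2 | alternative 1 | methyl (2Z,4S,5E)-2-(bromomethyl)-6-{[tert-butyl(dimethyl)silyl]oxymethyl}-5-[(2S)-5-(tert-butyldiphenylsilyloxy)pentan-2-yl]-4-[(4-methoxybenzyl)oxy]-8-oxoocta-2,5-dienoate | O=CC/C(CO[Si](C)(C)C(C)(C)C)=C(/[C@@H](C)CCCO[Si](c1ccccc1)(c1ccccc1)C(C)(C)C)[C@@H](OCc1ccc(OC)cc1)/C=C(\CBr)C(=O)OC
A3 | alternative 2 | (5S)-5-(benzyloxy)-2-[(2S)-5-(tert-butyldiphenylsilyloxy)pentan-2-yl]-3-(trimethylsilyl)cyclohex-2-en-1-one | O=C1C[C@H](OCc2ccccc2)CC([Si](C)(C)C)=C1[C@@H](C)CCCO[Si](c2ccccc2)(c2ccccc2)C(C)(C)C
A4 | alternative 2 | 3-(benzyloxy)cyclobutan-1-one | O=C1CC(OCc2ccccc2)C1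
A5 | alternative 2 | tert-butyl{[(4S)-4-methyl-6-(trimethylsilyl)hex-5-yn-1-yl]oxy}diphenylsilane | C[Si](C)(C)C#C[C@@H](C)CCCO[Si](c1ccccc1)(c1ccccc1)C(C)(C)C
A6 | alternative 3 | (3R,3aS,7aR)-5-[(2S)-5-(tert-butyldiphenylsilyloxy)pentan-2-yl]-3-[(dimethylamino)methyl]-6-{[(4-methoxybenzyl)oxy]methyl}-3,3a,7,7a-tetrahydro-1-benzofuran-2,4-dione (identical with 23) | COc1ccc(COCC2=C([C@@H](C)CCCO[Si](c3ccccc3)(c3ccccc3)C(C)(C)C)C(=O)[C@H]3[C@H](CN(C)C)C(=O)O[C@@H]3C2)cc1
A7 | alternative 3 | diethyl [(3S)-6-(tert-butyldiphenylsilyloxy)-1-{(3R,4S,5R)-3-[(dimethylamino)methyl]-5-{3-[(4-methoxybenzyl)oxy]-2-oxopropyl}-2-oxooxolan-4-yl}-3-methyl-1-oxohexan-2-yl]phosphonate (mixture at the phosphorus-bearing carbon) | CCOP(=O)(OCC)C([C@@H](C)CCCO[Si](c1ccccc1)(c1ccccc1)C(C)(C)C)C(=O)[C@H]1[C@H](CN(C)C)C(=O)O[C@@H]1CC(=O)COCc1ccc(OC)cc1
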